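**Plan**

- The retrosynthesis first removes the two benzyl ethers and opens the pyranone at O1–C2. It then cuts C3–C4 of the flavone: C4 sits on C4a, which lies between the oxygen-bearing carbons C5 and C8a, so C4 can be the carbon of a shielded, long-lived aryl nitrile oxide. C2 (phenyl) and C3 (methoxy) come from the pyrrolidine enamine of 2-methoxy-1-phenylethanone.
- Further cuts: the C8–CH2 bond of ring A (o-quinone methide plus the dihydrochalcone ring), then the aryl–acyl bond and the O-methyl bond of the dihydrochalcone.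
- Forward: 2,4,6-trihydroxytoluene is acylated and mono-methylated. 2,4,6-Trihydroxybenzaldehyde is dibenzylated, aminomethylated and joined to the dihydrochalcone through the CH2 bridge. MOM protection, oxime formation and oxidation give the nitrile oxide.
- Rings: the isoxazole arises in the cycloaddition. N–O cleavage and acid convert it into the pyranone (ring C), closed by the one ring A oxygen that carried an acid-labile MOM group. Hydrogenolysis then frees the 5- and 7-hydroxyls.
- Stereochemistry: the target has no stereocentre. The two sp3 centres of the transient dihydroisoxazole vanish on aromatization.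

Key step: step 10

Remark on the chemistry: the enamine is drawn as its Z isomer; its geometry is erased in the cycloaddition/elimination, so any E/Z mixture obtained would be used as such.

**Step 1**
Reactants: 1 2,4,6-trihydroxytoluene; 2 3-phenylpropanoic acid
Product: 3 3-phenyl-1-(2,4,6-trihydroxy-3-methylphenyl)propan-1-one
Conditions: BF3·OEt2 (neat), 90 °C; then aq. NaOAc
Reagents that add atoms: none
Why: Friedel–Crafts acylation of a phloroglucinol with the free acid in BF3·OEt2; the two open ring carbons of 1 are equivalent and the first acyl group deactivates the ring, so mono-acylation is expected.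

**Step 2**
Reactants: 3 3-phenyl-1-(2,4,6-trihydroxy-3-methylphenyl)propan-1-one
Product: 4 1-(2,6-dihydroxy-4-methoxy-3-methylphenyl)-3-phenylpropan-1-one
Conditions: Me2SO4 (1.0 equiv), K2CO3 (1.0 equiv), acetone, rt
Reagents that add atoms: dimethyl sulfate, COS(=O)(=O)OC
Why: Selective Williamson O-methylation; the 4-hydroxyl para to the acyl group is the most acidic and is not tied up in a hydrogen bond to the ketone, so it should react ahead of the two ortho hydroxyls.

**Step 3**
Reactants: 5 2,4,6-trihydroxybenzaldehyde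
Product: 6 2,4-bis(benzyloxy)-6-hydroxybenzaldehyde
Conditions: BnBr (2.1 equiv), K2CO3 (2.2 equiv), DMF, 0 °C to rt
Reagents that add atoms: benzyl bromide, BrCc1ccccc1
Why: Williamson benzylation; the para hydroxyl and one ortho hydroxyl are alkylated, while the last ortho hydroxyl, locked in a hydrogen bond to the formyl group, should stay free, as is usual for 2,4,6-trihydroxyaryl carbonyl compounds.

**Step 4**
Reactants: 6 2,4-bis(benzyloxy)-6-hydroxybenzaldehyde
Product: 7 4,6-bis(benzyloxy)-3-[(dimethylamino)methyl]-2-hydroxybenzaldehyde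
Conditions: Me2NCH2NMe2 (1.3 equiv), 1,4-dioxane, 70 °C
Reagents that add atoms: N,N,N',N'-tetramethylmethanediamine, CN(C)CN(C)C
Why: Phenolic Mannich aminomethylation; the acidic chelated phenol opens the aminal to an iminium phenoxide ion pair that should collapse at the ring carbon between the free hydroxyl and a benzyloxy group, which is also less crowded than the carbon between the two benzyloxy groups.

**Step 5**
Reactants: 7 4,6-bis(benzyloxy)-3-[(dimethylamino)methyl]-2-hydroxybenzaldehyde; 4 1-(2,6-dihydroxy-4-methoxy-3-methylphenyl)-3-phenylpropan-1-one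
Product: 9 4,6-bis(benzyloxy)-3-{[2,4-dihydroxy-6-methoxy-5-methyl-3-(3-phenylpropanoyl)phenyl]methyl}-2-hydroxybenzaldehyde, via o-quinone methide 8 (not isolated)
Conditions: PhMe, 110 °C, N2 sweep
Reagents that add atoms: none
Why: Thermal loss of dimethylamine from the Mannich base should give o-quinone methide 8, to which the phloroglucinol ring of 4 adds in Michael fashion through its only unsubstituted carbon (C-benzylation of a phenol by an o-quinone methide), restoring both aromatic rings.

**Step 6**
Reactants: 9 4,6-bis(benzyloxy)-3-{[2,4-dihydroxy-6-methoxy-5-methyl-3-(3-phenylpropanoyl)phenyl]methyl}-2-hydroxybenzaldehyde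
Product: 10 4,6-bis(benzyloxy)-2-(methoxymethoxy)-3-{[6-methoxy-2,4-bis(methoxymethoxy)-5-methyl-3-(3-phenylpropanoyl)phenyl]methyl}benzaldehyde
Conditions: NaH (3.3 equiv), MOMCl (3.6 equiv), DMF, 0 °C to rt
Reagents that add atoms: chloromethyl methyl ether, COCCl
Why: MOM ether formation (Williamson-type alkylation of the three phenoxides), with NaH limited to about one equivalent per phenol so that the ketone is not enolized.

**Step 7**
Reactants: 10 4,6-bis(benzyloxy)-2-(methoxymethoxy)-3-{[6-methoxy-2,4-bis(methoxymethoxy)-5-methyl-3-(3-phenylpropanoyl)phenyl]methyl}benzaldehyde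
Product: 11 (E)-oxime of 10
Conditions: 50% aq. NH2OH (1.5 equiv), EtOH/THF, rt
Reagents that add atoms: hydroxylamine, NO
Why: Oxime condensation, selective for the aldehyde because the aryl ketone flanked by two ortho MOM ethers condenses far more slowly; free hydroxylamine keeps the medium non-acidic for the MOM acetals.

**Step 8**
Reactants: 11 (E)-oxime of 10
Product: 12 4,6-bis(benzyloxy)-2-(methoxymethoxy)-3-{[6-methoxy-2,4-bis(methoxymethoxy)-5-methyl-3-(3-phenylpropanoyl)phenyl]methyl}benzonitrile oxide
Conditions: PhI(OAc)2 (1.1 equiv), MeOH, 0 °C; aq. NaHCO3 work-up, used at once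
Reagents that add atoms: none
Why: Oxidative dehydrogenation of an aldoxime to a nitrile oxide with a hypervalent iodine reagent, which brings no positive halogen that could attack the electron-rich CH of ring A; the two ortho oxygens shield the CNO carbon, so the dipole should persist and not dimerize to the furoxan.

**Step 9**
Reactants: 13 2-methoxy-1-phenylethanone; 14 pyrrolidine
Product: 15 (Z)-1-(2-methoxy-1-phenylethenyl)pyrrolidine
Conditions: TiCl4 (0.55 equiv), pyrrolidine (6 equiv), PhMe, 0 °C to rt; filter, concentrate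
Reagents that add atoms: none
Why: Titanium-mediated enamine condensation, in which TiCl4 acts as Lewis acid and water scavenger; this is the standard way to force enamine formation from aryl ketones.

**Step 10**
Reactants: 12 the nitrile oxide; 15 (Z)-1-(2-methoxy-1-phenylethenyl)pyrrolidine
Product: 17 3-[4,6-bis(benzyloxy)-2-(methoxymethoxy)-3-{[6-methoxy-2,4-bis(methoxymethoxy)-5-methyl-3-(3-phenylpropanoyl)phenyl]methyl}phenyl]-4-methoxy-5-phenyl-1,2-oxazole, via 5-pyrrolidinyl-4,5-dihydroisoxazole 16 (not isolated)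
Conditions: 15 (1.5 equiv), PhMe, rt to 50 °C; then AcOH (2 equiv), rt
Reagents that add atoms: none
Why: The nucleophilic methoxy-bearing carbon of enamine 15 attacks the electrophilic carbon of the nitrile oxide while the dipole oxygen closes onto the carbon carrying phenyl and nitrogen, an asynchronous 1,3-dipolar cycloaddition that forms the later C3–C4 and O1–C2 bonds of the flavone in one operation. The closest known reaction type is the cycloaddition of aryl nitrile oxides to enamines, which gives 5-amino-4,5-dihydroisoxazoles that lose the amine to become isoxazoles. The one new ring is the five-membered dihydroisoxazole of 16, closed by [3+2] union of the C–N–O dipole with the two alkene carbons. The two sp3 centres of 16 need no control, because protonation of the pyrrolidine nitrogen by acetic acid and elimination across C4–C5 should give the same aromatic isoxazole 17 from every diastereomer and from either enamine geometry. The step needs regioselectivity (methoxy on isoxazole C4, phenyl on C5) and chemoselectivity: the pyrrolidine nitrogen is the stronger donor and fixes the polarity of the alkene so that carbon–carbon bonding occurs at the methoxy-bearing carbon, while the two ortho oxygens of 12 slow furoxan formation and the hindered aryl ketone is no dipolarophile. Acid is added only after 12 is consumed, so that liberated pyrrolidine cannot add to the dipole.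

**Step 11**
Reactants: 17 the isoxazole
Product: 18 (E)-3-amino-3-Ar-2-methoxy-1-phenylprop-2-en-1-one (Ar = the aryl group bonded to the CNO carbon of 12)
Conditions: Mo(CO)6 (1.1 equiv), MeCN/H2O, 80 °C
Reagents that add atoms: none
Why: Reductive N–O cleavage of an isoxazole by zerovalent molybdenum in wet acetonitrile to the hydrogen-bonded vinylogous amide; the ketone, benzyl ethers and MOM acetals are not touched by this reagent.

**Step 12**
Reactants: 18 the vinylogous amide
Product: 20 5,7-bis(benzyloxy)-8-{[2,4-dihydroxy-6-methoxy-5-methyl-3-(3-phenylpropanoyl)phenyl]methyl}-3-methoxy-2-phenyl-4H-chromen-4-one, via triphenolic 1,3-diketone 19 (not isolated)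
Conditions: 2 M HCl, MeOH/THF/H2O, 60 °C
Reagents that add atoms: water, O
Why: Acid removes the three MOM acetals, hydrolyses the vinylogous amide to 1,3-diketone 19 and cyclodehydrates it as in the last stage of a Baker–Venkataraman flavone synthesis; on ring A only the oxygen next to the CH2 bridge is free, the other ortho oxygen being still benzylated, so the pyranone can close only to the 8-substituted flavone.

**Step 13**
Reactants: 20 the 5,7-di-O-benzyl flavone
Product: 21 8-{[2,4-dihydroxy-6-methoxy-5-methyl-3-(3-phenylpropanoyl)phenyl]methyl}-5,7-dihydroxy-3-methoxy-2-phenyl-4H-chromen-4-one (target)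
Conditions: H2 (1 atm), Pd/C, EtOAc/MeOH, rt
Reagents that add atoms: none
Why: Catalytic hydrogenolysis of the two aryl benzyl ethers; under these mild conditions the tetrasubstituted C2=C3 bond of the flavone, the hindered ketone and the diarylmethane link should not be reduced.

**Compound list**

1 | 2,4,6-trihydroxytoluene | Cc1c(O)cc(O)cc1O | starting material
2 | 3-phenylpropanoic acid | OC(=O)CCc1ccccc1 | starting material
3 | 3-phenyl-1-(2,4,6-trihydroxy-3-methylphenyl)propan-1-one | Cc1c(O)cc(O)c(C(=O)CCc2ccccc2)c1O | intermediate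
4 | 1-(2,6-dihydroxy-4-methoxy-3-methylphenyl)-3-phenylpropan-1-one | COc1cc(O)c(C(=O)CCc2ccccc2)c(O)c1C | intermediate
5 | 2,4,6-trihydroxybenzaldehyde | O=Cc1c(O)cc(O)cc1O | starting material
6 | 2,4-bis(benzyloxy)-6-hydroxybenzaldehyde | O=Cc1c(O)cc(OCc2ccccc2)cc1OCc1ccccc1 | intermediate
7 | 4,6-bis(benzyloxy)-3-[(dimethylamino)methyl]-2-hydroxybenzaldehyde | CN(C)Cc1c(O)c(C=O)c(OCc2ccccc2)cc1OCc1ccccc1 | intermediate
8 | 2,4-bis(benzyloxy)-5-methylidene-6-oxocyclohexa-1,3-diene-1-carbaldehyde (o-quinone methide) | C=C1C(=O)C(C=O)=C(OCc2ccccc2)C=C1OCc1ccccc1 | intermediate (not isolated)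
9 | 4,6-bis(benzyloxy)-3-{[2,4-dihydroxy-6-methoxy-5-methyl-3-(3-phenylpropanoyl)phenyl]methyl}-2-hydroxybenzaldehyde | O=Cc1c(O)c(Cc2c(OC)c(C)c(O)c(C(=O)CCc3ccccc3)c2O)c(OCc2ccccc2)cc1OCc1ccccc1 | intermediate
10 | 4,6-bis(benzyloxy)-2-(methoxymethoxy)-3-{[6-methoxy-2,4-bis(methoxymethoxy)-5-methyl-3-(3-phenylpropanoyl)phenyl]methyl}benzaldehyde | O=Cc1c(OCOC)c(Cc2c(OC)c(C)c(OCOC)c(C(=O)CCc3ccccc3)c2OCOC)c(OCc2ccccc2)cc1OCc1ccccc1 | intermediate
11 | (E)-oxime of 10 | O/N=C/c1c(OCOC)c(Cc2c(OC)c(C)c(OCOC)c(C(=O)CCc3ccccc3)c2OCOC)c(OCc2ccccc2)cc1OCc1ccccc1 | intermediate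
12 | 4,6-bis(benzyloxy)-2-(methoxymethoxy)-3-{[6-methoxy-2,4-bis(methoxymethoxy)-5-methyl-3-(3-phenylpropanoyl)phenyl]methyl}benzonitrile oxide | [O-][N+]#Cc1c(OCOC)c(Cc2c(OC)c(C)c(OCOC)c(C(=O)CCc3ccccc3)c2OCOC)c(OCc2ccccc2)cc1OCc1ccccc1 | intermediate
13 | 2-methoxy-1-phenylethanone | COCC(=O)c1ccccc1 | starting material
14 | pyrrolidine | C1CCNC1 | starting material
15 | (Z)-1-(2-methoxy-1-phenylethenyl)pyrrolidine (OMe cis to N; geometry of no consequence) | CO/C=C(/c1ccccc1)N1CCCC1 | intermediate
16 | 3-Ar-4-methoxy-5-phenyl-5-(pyrrolidin-1-yl)-4,5-dihydro-1,2-oxazole (Ar as in 12; racemic, C4/C5 configuration undefined and lost in the same step) | COC1C(c2c(OCOC)c(Cc3c(OC)c(C)c(OCOC)c(C(=O)CCc4ccccc4)c3OCOC)c(OCc3ccccc3)cc2OCc2ccccc2)=NOC1(c1ccccc1)N1CCCC1 | intermediate (not isolated)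
17 | 3-[4,6-bis(benzyloxy)-2-(methoxymethoxy)-3-{[6-methoxy-2,4-bis(methoxymethoxy)-5-methyl-3-(3-phenylpropanoyl)phenyl]methyl}phenyl]-4-methoxy-5-phenyl-1,2-oxazole | COc1c(-c2c(OCOC)c(Cc3c(OC)c(C)c(OCOC)c(C(=O)CCc4ccccc4)c3OCOC)c(OCc3ccccc3)cc2OCc2ccccc2)noc1-c1ccccc1 | intermediate
18 | (E)-3-amino-3-Ar-2-methoxy-1-phenylprop-2-en-1-one (Ar as in 12; NH2 cis to the benzoyl group) | N/C(c1c(OCOC)c(Cc2c(OC)c(C)c(OCOC)c(C(=O)CCc3ccccc3)c2OCOC)c(OCc2ccccc2)cc1OCc1ccccc1)=C(/OC)C(=O)c1ccccc1 | intermediate
19 | 1-[4,6-bis(benzyloxy)-3-{[2,4-dihydroxy-6-methoxy-5-methyl-3-(3-phenylpropanoyl)phenyl]methyl}-2-hydroxyphenyl]-2-methoxy-3-phenylpropane-1,3-dione (racemic at C2, enolizable) | COC(C(=O)c1ccccc1)C(=O)c1c(O)c(Cc2c(OC)c(C)c(O)c(C(=O)CCc3ccccc3)c2O)c(OCc2ccccc2)cc1OCc1ccccc1 | intermediate (not isolated)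
20 | 5,7-bis(benzyloxy)-8-{[2,4-dihydroxy-6-methoxy-5-methyl-3-(3-phenylpropanoyl)phenyl]methyl}-3-methoxy-2-phenyl-4H-chromen-4-one | COc1c(C)c(O)c(C(=O)CCc2ccccc2)c(O)c1Cc1c(OCc2ccccc2)cc(OCc2ccccc2)c2c(=O)c(OC)c(-c3ccccc3)oc12 | intermediate
21 | 8-{[2,4-dihydroxy-6-methoxy-5-methyl-3-(3-phenylpropanoyl)phenyl]methyl}-5,7-dihydroxy-3-methoxy-2-phenyl-4H-chromen-4-one | COc1c(C)c(O)c(C(=O)CCc2ccccc2)c(O)c1Cc1c(O)cc(O)c2c(=O)c(OC)c(-c3ccccc3)oc12 | target

**Totals**

Total step count: 13.
Longest linear sequence: 10 steps (steps 3, 4, 5, 6, 7, 8, 10, 11, 12, 13 from 5; equally steps 1, 2, 5, 6, 7, 8, 10, 11, 12, 13 from 1).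

**Steps most likely to fail**

Step 10. The cycloaddition may be slow, because the dipole is electron-rich and shielded on both sides and the enamine is trisubstituted. On warming, the dipole could then rearrange to the isocyanate or be intercepted by liberated amine before it meets the alkene. The fallback sets out from 12 and 13. The lithium enolate of 13 (LiN(SiMe3)2, THF, −78 °C) is added to 12. The enolate carbon attacks the nitrile oxide carbon and the oximate oxygen closes onto the ketone, which should give 3-Ar-4-methoxy-5-phenyl-4,5-dihydro-1,2-oxazol-5-ol F1. Dehydration (MsCl, Et3N, CH2Cl2, 0 °C) then returns to the route at 17.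

Step 4. Aminomethylation may go partly to the ring carbon between the two benzyloxy groups, or may stall because the phenol is held in its hydrogen bond to the aldehyde. The fallback sets out from 4 and fixes the position of the CH2 group by a tether.
- Purchased 3,5-bis(benzyloxy)phenol F2 is heated with phenylboronic acid and paraformaldehyde (cat. propanoic acid, PhMe, water removal). This should give 5,7-bis(benzyloxy)-2-phenyl-4H-1,3,2-benzodioxaborinine F3, in which the borate ester delivers the CH2 only ortho to the phenol oxygen.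
- Exchange of boron onto propane-1,3-diol frees 3,5-bis(benzyloxy)-2-(hydroxymethyl)phenol F4.
- F4 is added slowly to an excess of 4 in warm dioxane with catalytic pyridinium p-toluenesulfonate. Its o-quinone methide should be trapped at the one open carbon of 4, giving 1-{3-[(2,4-bis(benzyloxy)-6-hydroxyphenyl)methyl]-2,6-dihydroxy-4-methoxy-5-methylphenyl}-3-phenylpropan-1-one F5.
- Magnesium-mediated ortho-formylation (MgCl2, Et3N, paraformaldehyde, THF, reflux) can occur only at the single free carbon ortho to the ring A phenol and returns to the route at 9. Compounds 5, 6 and 7 are then not needed.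

Step 12. The benzyl ether ortho to the new carbonyl may be partly lost before ring closure, which would open a second direction of cyclization. Hydrolysis of the hindered vinylogous amide may also lag, or prolonged heating in acid may cleave the CH2 bridge. The fallback sets out from 17 and separates deprotection from ring closure.
- The three MOM groups are removed first on the acid-stable isoxazole (HCl, MeOH, rt), giving 1-{3-{[4,6-bis(benzyloxy)-2-hydroxy-3-(4-methoxy-5-phenyl-1,2-oxazol-3-yl)phenyl]methyl}-2,6-dihydroxy-4-methoxy-5-methylphenyl}-3-phenylpropan-1-one F6.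
- Mo(CO)6 in wet MeCN then opens the N–O bond to the o-hydroxyaryl vinylogous amide (E)-3-amino-3-[4,6-bis(benzyloxy)-3-{[2,4-dihydroxy-6-methoxy-5-methyl-3-(3-phenylpropanoyl)phenyl]methyl}-2-hydroxyphenyl]-2-methoxy-1-phenylprop-2-en-1-one F7.
- Warm aqueous acetic acid, too weak to touch benzyl ethers, closes the free phenol onto the benzoyl carbon and hydrolyses the resulting 4-imine, returning to the route at 20.

**Further compounds**

F1 | step 10 | 3-Ar-4-methoxy-5-phenyl-4,5-dihydro-1,2-oxazol-5-ol (Ar as in 12; racemic) | COC1C(c2c(OCOC)c(Cc3c(OC)c(C)c(OCOC)c(C(=O)CCc4ccccc4)c3OCOC)c(OCc3ccccc3)cc2OCc2ccccc2)=NOC1(O)c1ccccc1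
F2 | step 4 | 3,5-bis(benzyloxy)phenol | Oc1cc(OCc2ccccc2)cc(OCc2ccccc2)c1
F3 | step 4 | 5,7-bis(benzyloxy)-2-phenyl-4H-1,3,2-benzodioxaborinine | c1ccc(cc1)B1OCc2c(OCc3ccccc3)cc(OCc3ccccc3)cc2O1
F4 | step 4 | 3,5-bis(benzyloxy)-2-(hydroxymethyl)phenol | OCc1c(O)cc(OCc2ccccc2)cc1OCc1ccccc1
F5 | step 4 | 1-{3-[(2,4-bis(benzyloxy)-6-hydroxyphenyl)methyl]-2,6-dihydroxy-4-methoxy-5-methylphenyl}-3-phenylpropan-1-one | COc1c(C)c(O)c(C(=O)CCc2ccccc2)c(O)c1Cc1c(O)cc(OCc2ccccc2)cc1OCc1ccccc1
F6 | step 12 | 1-{3-{[4,6-bis(benzyloxy)-2-hydroxy-3-(4-methoxy-5-phenyl-1,2-oxazol-3-yl)phenyl]methyl}-2,6-dihydroxy-4-methoxy-5-methylphenyl}-3-phenylpropan-1-one | COc1c(-c2c(O)c(Cc3c(OC)c(C)c(O)c(C(=O)CCc4ccccc4)c3O)c(OCc3ccccc3)cc2OCc2ccccc2)noc1-c1ccccc1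
F7 | step 12 | (E)-3-amino-3-[4,6-bis(benzyloxy)-3-{[2,4-dihydroxy-6-methoxy-5-methyl-3-(3-phenylpropanoyl)phenyl]methyl}-2-hydroxyphenyl]-2-methoxy-1-phenylprop-2-en-1-one | N/C(c1c(O)c(Cc2c(OC)c(C)c(O)c(C(=O)CCc3ccccc3)c2O)c(OCc2ccccc2)cc1OCc1ccccc1)=C(/OC)C(=O)c1ccccc1
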